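## Retrosynthetic overview

- The strategy rests on one feature: the C1 ester carbon and the tertiary C12 hydroxyl can be the two ends of a ten-membered lactone (ring atoms C12, O, C1 to C8) fused to the cyclopentenone (ring C8–C12) through the C8–C12 bond. In that ring C7=C8 is endocyclic, so C6 must lie cis to C12 (7E), and C5=C6 is forced cis (5Z). The target is the methanolysis product of this lactone.
- The lactone comes from ring-closing metathesis that forms C5=C6 between a C12 hex-5-enoate and a C8 allylidene group.
- The metathesis precursor comes from acylation of C12–OH. The allylidene comes from aldol addition of acrolein at C8 and dehydration. Bromine at C10 comes from the enone through its epoxide and HBr, because Br2 would not spare C14=C15.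
- The hydroxy enone comes from (R)-4-silyloxycyclopentenone by anti 1,2-propargylation (sets C12), acetylide pentylation, cis-semihydrogenation, desilylation and oxidation at C9. The silyloxy enone comes from the cyclopentenediol monoacetate.
- Ring order: the five-membered ring is present from the start; the ten-membered lactone is closed in step 15 and opened in step 16.

Key step: step 15

Remark: locants C1–C20 are those of the prostanoic acid skeleton of the target (C1 ester carbon, ring C8–C12, C12 the carbinol carbon); compound names use ring locants.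

## Route

Step 1
Reactants: 1 (1R,4S)-cis-4-acetoxycyclopent-2-en-1-ol
Product: 2 (1S,4R)-4-[(tert-butyldimethylsilyl)oxy]cyclopent-2-en-1-yl acetate
Conditions: t-BuMe2SiCl, imidazole, DMF, rt
Reagents that add atoms: tert-butyldimethylsilyl chloride, CC(C)(C)[Si](C)(C)Cl
Why: Imidazole-mediated silyl ether formation caps the only free hydroxyl and touches neither stereocentre.

Step 2
Reactants: 2 (1S,4R)-4-[(tert-butyldimethylsilyl)oxy]cyclopent-2-en-1-yl acetate
Product: 3 (1S,4R)-4-[(tert-butyldimethylsilyl)oxy]cyclopent-2-en-1-ol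
Conditions: K2CO3 (0.2 equiv), MeOH, 0 °C to rt
Reagents that add atoms: none
Why: Carbonate-catalysed transesterification removes the acetate while the silyl ether stays, so the two oxygens are differentiated in the sense needed.

Step 3
Reactants: 3 (1S,4R)-4-[(tert-butyldimethylsilyl)oxy]cyclopent-2-en-1-ol
Product: 4 (4R)-4-[(tert-butyldimethylsilyl)oxy]cyclopent-2-en-1-one
Conditions: Dess–Martin periodinane (1.2 equiv), CH2Cl2, 0 °C to rt
Reagents that add atoms: none
Why: Dess–Martin oxidation of the allylic alcohol gives the enone under conditions too mild to eliminate the β-silyloxy group, leaving the silyloxy carbon (the future C9) as the single R stereocentre.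

Step 4
Reactants: 4 (4R)-4-[(tert-butyldimethylsilyl)oxy]cyclopent-2-en-1-one; 5 propargyl bromide (3-bromoprop-1-yne)
Product: 6 (1S,4R)-4-[(tert-butyldimethylsilyl)oxy]-1-(prop-2-yn-1-yl)cyclopent-2-en-1-ol (hydroxyl cis to the silyloxy group)
Conditions: Zn dust (activated), THF, 0 °C to rt; aqueous work-up
Reagents that add atoms: none
Why: Barbier propargylation in which allenylzinc bromide adds 1,2 to the ketone through a cyclic SE2' transition state (hence the homopropargylic, not the allenic, carbinol) from the face anti to the silyloxy group, which sets C12 with its hydroxyl cis to the OSi group.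

Step 5
Reactants: 6 (1S,4R)-4-[(tert-butyldimethylsilyl)oxy]-1-(prop-2-yn-1-yl)cyclopent-2-en-1-ol; 7 1-iodopentane
Product: 8 (1S,4R)-4-[(tert-butyldimethylsilyl)oxy]-1-(oct-2-yn-1-yl)cyclopent-2-en-1-ol
Conditions: n-BuLi (2.2 equiv), THF, −78 to −20 °C; then 7, DMPU, −20 °C to rt; H2O
Reagents that add atoms: none
Why: Acetylide alkylation of the alkoxide/acetylide dianion, in which the sp carbanion is far more nucleophilic toward the primary iodide than the hindered tertiary alkoxide; building the oct-2-ynyl chain this way avoids the propargyl/allenyl ambiguity of a γ-alkylated propargyl metal.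

Step 6
Reactants: 8 (1S,4R)-4-[(tert-butyldimethylsilyl)oxy]-1-(oct-2-yn-1-yl)cyclopent-2-en-1-ol
Product: 9 (1S,4R)-4-[(tert-butyldimethylsilyl)oxy]-1-[(2Z)-oct-2-en-1-yl]cyclopent-2-en-1-ol
Conditions: H2 (1 atm), Pd/CaCO3 poisoned with Pb(OAc)2, quinoline, EtOAc, rt
Reagents that add atoms: none
Why: Lindlar semihydrogenation adds H2 syn to the alkyne and stops at the alkene, giving the 14Z geometry and leaving the ring alkene alone.

Step 7
Reactants: 9 (1S,4R)-4-[(tert-butyldimethylsilyl)oxy]-1-[(2Z)-oct-2-en-1-yl]cyclopent-2-en-1-ol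
Product: 10 (1S,4R)-1-[(2Z)-oct-2-en-1-yl]cyclopent-2-ene-1,4-diol
Conditions: Bu4NF, THF, 0 °C to rt
Reagents that add atoms: none
Why: Fluoride-induced desilylation frees the C9 hydroxyl under non-acidic conditions that spare the tertiary allylic alcohol.

Step 8
Reactants: 10 (1S,4R)-1-[(2Z)-oct-2-en-1-yl]cyclopent-2-ene-1,4-diol
Product: 11 (4S)-4-hydroxy-4-[(2Z)-oct-2-en-1-yl]cyclopent-2-en-1-one
Conditions: Dess–Martin periodinane (1.1 equiv), CH2Cl2, 0 °C
Reagents that add atoms: none
Why: Dess–Martin oxidation converts the secondary allylic alcohol into the enone, cannot oxidise the tertiary alcohol and, unlike chromium oxidants, does not transpose it; the C9 stereocentre, having controlled C12, is erased.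

Step 9
Reactants: 11 (4S)-4-hydroxy-4-[(2Z)-oct-2-en-1-yl]cyclopent-2-en-1-one
Product: 12 (4S)-2,3-epoxy-4-hydroxy-4-[(2Z)-oct-2-en-1-yl]cyclopentan-1-one (epoxide face as formed)
Conditions: 30% aq H2O2, NaOH (0.2 equiv), MeOH, −20 to 0 °C
Reagents that add atoms: hydrogen peroxide, OO
Why: Weitz–Scheffer nucleophilic epoxidation (conjugate addition of hydroperoxide, then ring closure) attacks only the electron-poor C10=C11 bond and not the isolated C14=C15 alkene that electrophilic bromination would destroy; the two epoxide stereocentres are removed in step 10.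

Step 10
Reactants: 12 (4S)-2,3-epoxy-4-hydroxy-4-[(2Z)-oct-2-en-1-yl]cyclopentan-1-one
Product: 15 (4S)-2-bromo-4-hydroxy-4-[(2Z)-oct-2-en-1-yl]cyclopent-2-en-1-one, via bromohydrin 13 (not isolated), via bromohydrin mesylate 14 (not isolated)
Conditions: 48% aq HBr (1.2 equiv), THF, 0 °C; crude, then MsCl (1.2 equiv), Et3N (3 equiv), CH2Cl2, −20 to 0 °C
Reagents that add atoms: hydrogen bromide, Br
Why: Acid-promoted opening of the α,β-epoxy ketone by bromide at the carbonyl-activated α-carbon C10 (the classical epoxy ketone to α-halo enone conversion), followed by selective mesylation of the secondary C11 hydroxyl and E1cB elimination, restores C10=C11 with bromine on C10 while the hindered tertiary C12 hydroxyl is not sulfonylated.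

Step 11
Reactants: 15 (4S)-2-bromo-4-hydroxy-4-[(2Z)-oct-2-en-1-yl]cyclopent-2-en-1-one; 16 acrolein
Product: 17 (4S)-2-bromo-4-hydroxy-5-(1-hydroxyprop-2-en-1-yl)-4-[(2Z)-oct-2-en-1-yl]cyclopent-2-en-1-one (mixture at the two new centres)
Conditions: LiN(SiMe3)2 (2.2 equiv), THF, −78 °C; then 16, −78 °C; AcOH quench
Reagents that add atoms: none
Why: Directed aldol addition in which the dilithio alkoxide/enolate (C8 carries the only enolisable hydrogens) adds 1,2 to acrolein at −78 °C; the configurations at the new C7 and C8 centres are immaterial because both are lost in step 12.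

Step 12
Reactants: 17 (4S)-2-bromo-4-hydroxy-5-(1-hydroxyprop-2-en-1-yl)-4-[(2Z)-oct-2-en-1-yl]cyclopent-2-en-1-one
Product: 19 (4R,5E)-2-bromo-4-hydroxy-4-[(2Z)-oct-2-en-1-yl]-5-(prop-2-en-1-ylidene)cyclopent-2-en-1-one, via allylic mesylate 18 (not isolated)
Conditions: MsCl (1.2 equiv), Et3N (3 equiv), CH2Cl2, −40 to 0 °C, dark
Reagents that add atoms: none
Why: Selective mesylation of the secondary allylic hydroxyl and E1cB elimination through the C8 enolate give the exocyclic alkene, expected mainly as the 7E isomer in which the vinyl group avoids the C9 carbonyl oxygen; the minor 7Z isomer is removed by chromatography.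

Step 13
Reactants: 20 hex-5-enoic acid
Product: 21 hex-5-enoyl chloride
Conditions: (COCl)2, DMF (cat.), CH2Cl2, 0 °C to rt; used crude
Reagents that add atoms: oxalyl chloride, ClC(=O)C(Cl)=O
Why: Acid chloride formation with oxalyl chloride under DMF (Vilsmeier-type) catalysis is clean at room temperature and leaves the terminal alkene untouched.

Step 14
Reactants: 19 (4R,5E)-2-bromo-4-hydroxy-4-[(2Z)-oct-2-en-1-yl]-5-(prop-2-en-1-ylidene)cyclopent-2-en-1-one; 21 hex-5-enoyl chloride
Product: 22 (1R,5E)-3-bromo-1-[(2Z)-oct-2-en-1-yl]-4-oxo-5-(prop-2-en-1-ylidene)cyclopent-2-en-1-yl hex-5-enoate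
Conditions: DMAP (0.3 equiv), Et3N (3 equiv), CH2Cl2, 0 °C to rt, dark
Reagents that add atoms: none
Why: DMAP-catalysed acylation (acylpyridinium or ketene pathway) esterifies the tertiary C12 hydroxyl, and because C8 now carries no hydrogen the new β-acyloxy ketone cannot lose the carboxylate by E1cB elimination.

Step 15
Reactants: 22 (1R,5E)-3-bromo-1-[(2Z)-oct-2-en-1-yl]-4-oxo-5-(prop-2-en-1-ylidene)cyclopent-2-en-1-yl hex-5-enoate
Product: 23 (5Z,7E,12R,14Z)-10-bromo-9-oxoprosta-5,7,10,14-tetraen-1,12-olide (bicyclic ten-membered lactone)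
Conditions: (H2IMes)(PCy3)Cl2Ru=CHPh (second-generation Grubbs catalyst, 10 mol% in two portions), 1,4-benzoquinone (20 mol%), CH2Cl2 (1 mM), 40 °C, Ar sparge, dark
Reagents that add atoms: none
Why: The catalyst initiates at the hexenoate vinyl group, the only unhindered and electron-neutral terminal alkene, and the resulting ruthenium alkylidene at C5 undergoes [2+2] cycloaddition with the C6=CH2 terminus of the allylidene group and cycloreversion, forming C5=C6 and releasing ethene. The closest known reaction type is ring-closing metathesis to ten-membered lactones and to macrocyclic 1,3-dienes from a terminal alkene and a terminal diene. The ten-membered ring (C12, O, C1 to C8) closes as a macrocyclisation onto the existing cyclopentenone, with C7=C8 and the C8–C12 bond becoming part of both rings; no stereocentre is formed and C12 is not touched. Only the 7E isomer, in which C6 is cis to C12, can reach the tether, and with C7=C8 cis within the ring a trans C5=C6 bond would be severely strained, so the 5Z alkene is expected from ring strain. The step needs reaction at the two terminal alkenes in preference to C14=C15 and C10=C11 and ring closure in preference to dimerisation: high dilution favours closure, C10=C11 is trisubstituted and electron-poor, and C14=C15 is 1,2-disubstituted and sits next to the quaternary C12. Productive metathesis at the diene terminus leaves ruthenium on the departing CH2 and not on C6, so the C6 carbene that could close a six-membered ring onto C14 is not an intermediate of the intended cycle.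

Step 16
Reactants: 23 (5Z,7E,12R,14Z)-10-bromo-9-oxoprosta-5,7,10,14-tetraen-1,12-olide
Product: 24 methyl (5Z,7E,12R,14Z)-10-bromo-12-hydroxy-9-oxoprosta-5,7,10,14-tetraen-1-oate (bromovulone I)
Conditions: K2CO3 (0.2 equiv), MeOH, 0 °C, dark
Reagents that add atoms: methanol, CO
Why: Base-catalysed transesterification in which methoxide attacks the unhindered lactone carbonyl C1 and the strained ring opens to the methyl ester and the C12 alkoxide, which cannot undergo retro-aldol cleavage because C8 and C11 are both sp2; low temperature and catalytic base limit reversible methoxide addition to the dienone.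

## Compound list

1 | (1R,4S)-cis-4-acetoxycyclopent-2-en-1-ol | CC(=O)O[C@@H]1C=C[C@H](O)C1 | starting material
2 | (1S,4R)-4-[(tert-butyldimethylsilyl)oxy]cyclopent-2-en-1-yl acetate | CC(=O)O[C@@H]1C=C[C@H](O[Si](C)(C)C(C)(C)C)C1 | intermediate
3 | (1S,4R)-4-[(tert-butyldimethylsilyl)oxy]cyclopent-2-en-1-ol | O[C@@H]1C=C[C@H](O[Si](C)(C)C(C)(C)C)C1 | intermediate
4 | (4R)-4-[(tert-butyldimethylsilyl)oxy]cyclopent-2-en-1-one | O=C1C=C[C@H](O[Si](C)(C)C(C)(C)C)C1 | intermediate
5 | propargyl bromide (3-bromoprop-1-yne) | C#CCBr | starting material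
6 | (1S,4R)-4-[(tert-butyldimethylsilyl)oxy]-1-(prop-2-yn-1-yl)cyclopent-2-en-1-ol | C#CC[C@@]1(O)C=C[C@H](O[Si](C)(C)C(C)(C)C)C1 | intermediate
7 | 1-iodopentane | CCCCCI | starting material
8 | (1S,4R)-4-[(tert-butyldimethylsilyl)oxy]-1-(oct-2-yn-1-yl)cyclopent-2-en-1-ol | CCCCCC#CC[C@@]1(O)C=C[C@H](O[Si](C)(C)C(C)(C)C)C1 | intermediate
9 | (1S,4R)-4-[(tert-butyldimethylsilyl)oxy]-1-[(2Z)-oct-2-en-1-yl]cyclopent-2-en-1-ol | CCCCC/C=C\C[C@@]1(O)C=C[C@H](O[Si](C)(C)C(C)(C)C)C1 | intermediate
10 | (1S,4R)-1-[(2Z)-oct-2-en-1-yl]cyclopent-2-ene-1,4-diol | CCCCC/C=C\C[C@@]1(O)C=C[C@H](O)C1 | intermediate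
11 | (4S)-4-hydroxy-4-[(2Z)-oct-2-en-1-yl]cyclopent-2-en-1-one | CCCCC/C=C\C[C@@]1(O)C=CC(=O)C1 | intermediate
12 | (4S)-2,3-epoxy-4-hydroxy-4-[(2Z)-oct-2-en-1-yl]cyclopentan-1-one | CCCCC/C=C\C[C@@]1(O)C2OC2C(=O)C1 | intermediate
13 | (4S)-2-bromo-3,4-dihydroxy-4-[(2Z)-oct-2-en-1-yl]cyclopentan-1-one (bromohydrin) | CCCCC/C=C\C[C@@]1(O)C(O)C(Br)C(=O)C1 | intermediate (not isolated)
14 | 3-O-methanesulfonate of 13 (bromohydrin mesylate) | CCCCC/C=C\C[C@@]1(O)C(OS(C)(=O)=O)C(Br)C(=O)C1 | intermediate (not isolated)
15 | (4S)-2-bromo-4-hydroxy-4-[(2Z)-oct-2-en-1-yl]cyclopent-2-en-1-one | CCCCC/C=C\C[C@@]1(O)C=C(Br)C(=O)C1 | intermediate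
16 | acrolein | C=CC=O | starting material
17 | (4S)-2-bromo-4-hydroxy-5-(1-hydroxyprop-2-en-1-yl)-4-[(2Z)-oct-2-en-1-yl]cyclopent-2-en-1-one | CCCCC/C=C\C[C@@]1(O)C=C(Br)C(=O)C1C(O)C=C | intermediate
18 | methanesulfonate of the secondary allylic hydroxyl of 17 (allylic mesylate) | CCCCC/C=C\C[C@@]1(O)C=C(Br)C(=O)C1C(OS(C)(=O)=O)C=C | intermediate (not isolated)
19 | (4R,5E)-2-bromo-4-hydroxy-4-[(2Z)-oct-2-en-1-yl]-5-(prop-2-en-1-ylidene)cyclopent-2-en-1-one | CCCCC/C=C\C[C@@]1(O)C=C(Br)C(=O)/C1=C/C=C | intermediate
20 | hex-5-enoic acid | C=CCCCC(=O)O | starting material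
21 | hex-5-enoyl chloride | C=CCCCC(=O)Cl | intermediate
22 | (1R,5E)-3-bromo-1-[(2Z)-oct-2-en-1-yl]-4-oxo-5-(prop-2-en-1-ylidene)cyclopent-2-en-1-yl hex-5-enoate | CCCCC/C=C\C[C@@]1(OC(=O)CCCC=C)C=C(Br)C(=O)/C1=C/C=C | intermediate
23 | (5Z,7E,12R,14Z)-10-bromo-9-oxoprosta-5,7,10,14-tetraen-1,12-olide | CCCCC/C=C\C[C@]12OC(=O)CCC/C=C\C=C1\C(=O)C(Br)=C2 | intermediate
24 | methyl (5Z,7E,12R,14Z)-10-bromo-12-hydroxy-9-oxoprosta-5,7,10,14-tetraen-1-oate (bromovulone I) | CCCCC/C=C\C[C@@]1(O)C=C(Br)C(=O)/C1=C/C=C\CCCC(=O)OC | target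

## Step count and risks

Total step count: 16. Longest linear sequence: 15 (steps 1 to 12 and 14 to 16; step 13 is a one-step branch).

Steps most likely to fail:

1. Step 15 (ring-closing metathesis). The ruthenium carbene may engage the C14=C15 alkene, which would close a six-membered ring between C6 and C14 with loss of hept-1-ene. Alternatively the strained ten-membered ring may close too slowly, so that head-to-tail oligomerisation or a 5E closure takes over. Fallback: the tether is given up and C7=C8 is made by aldol condensation with an aldehyde that already holds the cis C5=C6 bond, setting out from 15. Methyl 5-oxopentanoate is treated with the ylide from (1,3-dioxolan-2-ylmethyl)triphenylphosphonium bromide (KOt-Bu, THF, −78 °C) to give, mainly as the cis isomer, methyl (5Z)-6-(1,3-dioxolan-2-yl)hex-5-enoate F1. Its acetal is cleaved under mild acid (oxalic acid on wet SiO2, 0 °C) to methyl (5Z)-7-oxohept-5-enoate F2. The dilithio derivative of 15 (LiN(SiMe3)2, THF, −78 °C) is added to F2 to give the C7 aldol adduct F3. Selective mesylation of its secondary hydroxyl (MsCl, Et3N, −40 to 0 °C) gives the allylic mesylate F4, which eliminates in the same flask and comes back to the route at 24.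

2. Step 16 (lactone methanolysis). Methoxide may add reversibly at C7 or C11 of the cross-conjugated dienone and scramble the 7E and 5Z geometry, or the tertiary-alkyl ester may resist alcoholysis at a temperature the dienone tolerates. Fallback: setting out from 23, the lactone is hydrolysed under near-neutral conditions with Me3SnOH (1,2-dichloroethane, 60 °C) to (5Z,7E,12R,14Z)-10-bromo-12-hydroxy-9-oxoprosta-5,7,10,14-tetraen-1-oic acid F5. The acid is methylated with Me3SiCHN2 (MeOH/toluene, 0 °C), which comes back to the route at 24.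

3. Step 14 (acylation of the tertiary C12 hydroxyl). The hindered hydroxyl next to the alkylidene may acylate slowly, while DMAP or chloride adds to the trienone and the terminal diene polymerises. Fallback: the hydroxyl is acylated before the diene exists, setting out from 17. Both hydroxyls of 17 are esterified with excess 21 (DMAP, Et3N, CH2Cl2, rt) to give the bis(hex-5-enoate) F6. DBU then expels the C7 carboxylate by E1cB elimination, which forms the 7E allylidene and comes back to the route at 22.

Further compounds
F1 | step 15 | methyl (5Z)-6-(1,3-dioxolan-2-yl)hex-5-enoate | COC(=O)CCC/C=C\C1OCCO1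
F2 | step 15 | methyl (5Z)-7-oxohept-5-enoate | COC(=O)CCC/C=C\C=O
F3 | step 15 | methyl (5Z)-7-{(2S)-3-bromo-2-hydroxy-2-[(2Z)-oct-2-en-1-yl]-5-oxocyclopent-3-en-1-yl}-7-hydroxyhept-5-enoate | CCCCC/C=C\C[C@@]1(O)C=C(Br)C(=O)C1C(O)/C=C\CCCC(=O)OC
F4 | step 15 | 7-O-methanesulfonate of F3 | CCCCC/C=C\C[C@@]1(O)C=C(Br)C(=O)C1C(OS(C)(=O)=O)/C=C\CCCC(=O)OC
F5 | step 16 | (5Z,7E,12R,14Z)-10-bromo-12-hydroxy-9-oxoprosta-5,7,10,14-tetraen-1-oic acid | CCCCC/C=C\C[C@@]1(O)C=C(Br)C(=O)/C1=C/C=C\CCCC(=O)O
F6 | step 14 | bis(hex-5-enoate) of 17 | CCCCC/C=C\C[C@@]1(OC(=O)CCCC=C)C=C(Br)C(=O)C1C(OC(=O)CCCC=C)C=C
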